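Abbreviations: TBS = tert-butyldimethylsilyl, TIPS = triisopropylsilyl, TES = triethylsilyl; TBSO, TIPSO and TESO are the corresponding silyloxy groups. Atom numbers C2, C3, C4, C4a, C5–C8, C8a, O1 and C9 (the carbinol carbon) are those of the chromanone target 22.

## The problem

Target 22 is a chroman-4-one whose ring C is a cyclic hemiacetal: O1 joins C8a of a hexasubstituted ring A (5-OH, 6-OMe, 7-OH, 8-Me) to the lactol carbon C2, and C3, next to the C4 ketone, carries the (S)-hydroxy(4-hydroxyphenyl)methyl group (C9). Of the three contiguous stereocentres (2S,3R,9S), C2 is a hemiacetal carbon and C3 is the α-carbon of a ketone that is also a masked β-keto aldehyde, so both equilibrate by ring–chain tautomerism and enolisation. C9 alone is configurationally stable; it must be set by a reagent and can then only bias C3 and C2 thermodynamically (2,3-trans, 3,9-syn). The lactol loses water to the chromone under acid, and the open-chain tautomer is the aldol adduct of a 1,3-dicarbonyl compound with an electron-rich aldehyde, so it is prone to retro-aldol cleavage and to Knoevenagel-type dehydration. The 4-hydroxybenzylic carbinol ionises easily and the tetraoxygenated ring is readily oxidised, so the last steps must run close to neutrality and all protecting groups must leave with fluoride. Ring A offers two ortho phenols, O5 and O8a, to the C2 carbon, and the lactol must end on O8a. The feature that opens the route is that C3 bears both the C4 aryl ketone and the formyl-level carbon C2. This 2-substituted 1,3-dicarbonyl array can be hidden in the N–O bond of an isoxazole (C4 as C=N, C2 as the ring CH on oxygen), with C9 as an exocyclic aroyl ketone. That isoxazole is the cycloadduct of a ring A nitrile oxide with an enaminone in which the C3–C9 bond already exists.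

## Retrosynthesis

**Lactol and silyl ethers (22 ⇒ 19).** The O1–C2 hemiacetal bond and the five O–Si bonds are cut together, giving the fully silylated open-chain hydroxymethylene ketone 19. Any species with free O8a and C2 at the aldehyde level closes by itself (through 20 and 21), so no separate ring-forming step is needed. The alternative cut, C2–C3 (formylation of a chromanone enolate), would need strong base on a β-oxygenated ketone. The forward step needs buffered fluoride and must unveil the C9 hydroxyl last, after the ring has closed.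

**C4=O and the N–O bond (19 ⇒ 18 ⇒ 17).** The C4 carbonyl oxygen is exchanged for nitrogen (enaminal 18) and N is reconnected to the C2 oxygen, giving the aromatic isoxazole 17. An acetal or enol ether at C2 would leave the Knoevenagel-labile 1,3-dicarbonyl exposed; the isoxazole hides both carbonyls and is inert to reduction and silylation. The forward steps are reductive N–O cleavage and hydrolysis of the vinylogous formamide. Nitrogen must leave C4 before O8a is freed, because a free O8a would close onto C2 and drain the material to the chromone through a 4-aminobenzopyrylium ion.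

**C9–O–Si and C9–H (17 ⇒ 16 ⇒ 15).** Removing the silyl group and the carbinol hydrogen gives the diaryl-type ketone 15, which has no stereocentre. The forward reduction must distinguish the ortho-flanked isoxazolyl group from the para-substituted phenyl group; this is the only reagent-controlled stereochemical event of the route.

**C3–C4 and C2–O (15 ⇒ 9 + 13).** The isoxazole is cut into nitrile oxide 9 and enaminone 13. This removes ring A and the whole C2–C3–C9 chain in one operation, and the enaminone polarity allows only one regiochemistry. A cut at C3–C9 (aldol) would create the retro-aldol-prone bond late; here that bond is bought as the acetyl group of 10.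

**Nitrile oxide (9 ⇒ 7 ⇒ 6 ⇒ 5).** The dipole comes from aldoxime 7 by chlorination and dehydrochlorination (through 8), the oxime from aldehyde 6, and 6 from trihydroxy aldehyde 5 by silylation. Hexasubstitution is an asset: no ring position can be chlorinated and the two ortho substituents make 9 persistent.

**Ring A (5 ⇒ 4 ⇒ 3 ⇒ 1).** The C6 methoxy group is cut to a C–Br bond (4), the bromine to C–H (3), and the formyl group to the symmetric phenol 1. Formylation first leaves a single free position, so bromination and methoxylation are unambiguous and no protecting groups are needed.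

**Enaminone (13 ⇒ 11 + 12 ⇒ 10).** The C2–C3 bond is cut to the silylated acetophenone 11 and the amide acetal 12; 11 comes from 10. The acetyl methyl carbon becomes C3, the carbonyl carbon C9 and the acetal carbon C2.

## Roads not taken

**Alternative 1:** Moore ring expansion. The cut is the C4a–C8a bond of ring A. Heating cyclobutenone A1 should open it to a dienylketene that closes by 6π electrocyclisation to phenol A2.
- Merits: the four ring oxygens come out fully differentiated (O8a free, O5 as ethyl ether, O7 as isopropyl ether, O6 as methyl ether). In this respect it is better than the chosen plan, which leaves the O5/O8a choice in the lactol closure to thermodynamics.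
- Weak points: the key step is spent on ring A, which the chosen route reaches in three steps from 1. A2 still lacks C4, C3, C2 and C9 and all three stereocentres, and C4a must later be acylated on a pentasubstituted ring. The ethyl and isopropyl ethers must finally be cleaved with boron halides beside the C6 methyl ether, the lactol and the benzylic carbinol.
- Comparison: the chosen plan offsets its lack of oxygen differentiation with convergence and a fluoride-only deprotection.

**Alternative 2:** formate O-to-C transfer. The cut is C2–C3. The C3 lithium enolate of aryl formate ketone A3 should attack the formate carbonyl and give, after cold protonation, the silylated lactol A4.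
- Merits: ring C forms directly at the right oxidation level. The formate sits on O8a, so the ring-closure regiochemistry is fixed. There is no nitrogen to exchange and no chromone-prone intermediate. On these points it is better than the chosen plan, whose weakest step is the N-to-O exchange at C4.
- Weak points: A3 needs O8a distinguished from O5 and O7, and an enantioselective acetate-type aldol of a hindered aryl methyl ketone to set C9. Aryl formates are labile acyl donors that may not survive enolate generation. The β-silyloxy enolate can expel silyloxide. The lactolate can reopen to the β-keto aldehyde enolate and erase kinetic control at C3. Removal of the secondary silyl ether from A4 meets the same difficulty as the last step here.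
- Comparison: the chosen plan buys the C3–C9 bond instead of making it, brings ring A in as a robust dipole without oxygen differentiation, and keeps every intermediate up to step 12 a stable aromatic compound.

**Alternative 3:** silyloxyfuran–ynone Diels–Alder. The cuts are C6–C7 and C8–C8a. Furan A5 should add ynone A6 across its 2- and 5-positions, and the oxanorbornadiene should open to phenol A7.
- Merits: ring A is assembled convergently with O5, O6 and O8a distinguished and the C7 oxygen latent in an acetyl group, again better than the chosen plan on oxygen differentiation.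
- Weak points: 2-silyloxyfurans tend to react with ynones as vinylogous silyl ketene acetals (conjugate addition at C5) and not as dienes. A7 then needs a Baeyer–Villiger step, a silyl-to-methyl exchange at O6 and acylation at C4a before the C2–C3–C9 problem is even approached.
- Comparison: it is longer and solves a problem that 1 solves more cheaply.

Key step: step 9

Assumption: C2 and C3 of 22 are labile centres, so the (2S,3R) arrangement and closure onto O8a (not O5) are taken to be the thermodynamically preferred outcome for a (9S) carbinol; only C9 is set by reagent control.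

## Route

Step 1
Reactants: 1 2,4,6-trihydroxytoluene
Product: 3 2,4,6-trihydroxy-3-methylbenzaldehyde, via Vilsmeier iminium chloride 2 (not isolated)
Conditions: POCl3, DMF, EtOAc, 0 → 23 °C; then H2O, 60 °C
Reagents that add atoms: N,N-dimethylformamide, CN(C)C=O; water, O
Why: Vilsmeier–Haack formylation of a phloroglucinol; the two free positions are equivalent by symmetry, the first formyl group deactivates the ring against a second attack, and iminium salt 2 is hydrolysed on warming with water.

Step 2
Reactants: 3 2,4,6-trihydroxy-3-methylbenzaldehyde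
Product: 4 3-bromo-2,4,6-trihydroxy-5-methylbenzaldehyde
Conditions: NBS (1.0 equiv), MeCN, −20 → 0 °C
Reagents that add atoms: N-bromosuccinimide, O=C1CCC(=O)N1Br
Why: Electrophilic aromatic bromination at the only remaining ring C–H, activated by three hydroxyl groups; one equivalent in the cold limits ipso attack at the formyl-bearing carbon.

Step 3
Reactants: 4 3-bromo-2,4,6-trihydroxy-5-methylbenzaldehyde
Product: 5 2,4,6-trihydroxy-3-methoxy-5-methylbenzaldehyde
Conditions: NaOMe (excess), CuBr (20 mol%), MeOH/DMF, 100 °C, Ar; then aq. HCl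
Reagents that add atoms: sodium methoxide, C[O-].[Na+]
Why: Copper-catalysed Ullmann-type methoxylation of a bromophenol aldehyde (the reaction type that turns bromovanillin-type aldehydes into their methoxy analogues); monovalent copper activates the C–Br bond flanked by two phenoxides and methoxide replaces bromide, while the aldehyde is shielded as part of the polyphenoxide.

Step 4
Reactants: 5 2,4,6-trihydroxy-3-methoxy-5-methylbenzaldehyde
Product: 6 2,4,6-tris(TBSO)-3-methoxy-5-methylbenzaldehyde
Conditions: TBSCl, imidazole, 4-(dimethylamino)pyridine (cat.), DMF, 23 → 45 °C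
Reagents that add atoms: tert-butyldimethylsilyl chloride, CC(C)(C)[Si](C)(C)Cl
Why: Exhaustive O-silylation of phenols; the para hydroxyl reacts first and the two chelated ortho hydroxyls follow on warming, and silyl ethers are chosen because they leave with buffered fluoride at the end.

Step 5
Reactants: 6 2,4,6-tris(TBSO)-3-methoxy-5-methylbenzaldehyde
Product: 7 (E)-2,4,6-tris(TBSO)-3-methoxy-5-methylbenzaldehyde oxime
Conditions: NH2OH·HCl, pyridine, EtOH, 23 °C
Reagents that add atoms: hydroxylamine hydrochloride, Cl.NO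
Why: Condensation of the aldehyde with hydroxylamine to the E aldoxime; pyridine buffers the hydrochloride so the aryl silyl ethers stay intact.

Step 6
Reactants: 7 (E)-2,4,6-tris(TBSO)-3-methoxy-5-methylbenzaldehyde oxime
Product: 9 2,4,6-tris(TBSO)-3-methoxy-5-methylbenzonitrile oxide, via hydroximoyl chloride 8 (not isolated)
Conditions: NCS, DMF, 0 → 23 °C; then Et3N, Et2O, 0 °C
Reagents that add atoms: none
Why: Chlorination of the aldoxime carbon gives 8 and triethylamine removes HCl (1,3-dehydrochlorination) to the nitrile oxide; the ring has no free position for chlorination and the two ortho silyloxy groups make 9 a persistent dipole of the mesitonitrile oxide type.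

Step 7
Reactants: 10 4'-hydroxyacetophenone
Product: 11 1-[4-(TIPSO)phenyl]ethan-1-one
Conditions: TIPSCl, imidazole, DMF, 23 °C
Reagents that add atoms: triisopropylsilyl chloride, CC(C)[Si](Cl)(C(C)C)C(C)C
Why: Phenol silylation; the TIPS ether is preferred to TBS on this ring because it has to survive the hot amide acetal and the methoxide it releases in step 8.

Step 8
Reactants: 11 1-[4-(TIPSO)phenyl]ethan-1-one; 12 N,N-dimethylformamide dimethyl acetal
Product: 13 (E)-3-(dimethylamino)-1-[4-(TIPSO)phenyl]prop-2-en-1-one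
Conditions: PhMe, 100 °C, removal of MeOH
Reagents that add atoms: none
Why: Enaminone formation by condensation of a methyl ketone with an amide acetal (enol attack on the methoxyiminium ion, loss of two methanol) gives the E push–pull alkene; the acetyl carbons become C3 and C9 and the acetal carbon becomes C2.

Step 9
Reactants: 9 2,4,6-tris(TBSO)-3-methoxy-5-methylbenzonitrile oxide; 13 (E)-3-(dimethylamino)-1-[4-(TIPSO)phenyl]prop-2-en-1-one
Product: 15 {3-[2,4,6-tris(TBSO)-3-methoxy-5-methylphenyl]-1,2-oxazol-4-yl}[4-(TIPSO)phenyl]methanone, via 5-(dimethylamino)isoxazoline 14 (not isolated)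
Conditions: PhMe, 23 → 70 °C, Ar sweep
Reagents that add atoms: none
Why: This is the nitrile oxide–enaminone [3+2] cycloaddition followed by loss of the amine, the established route from β-enaminones to 4-acylisoxazoles. The enaminone HOMO has its large coefficient on the α-carbon (C3), which bonds to the electrophilic dipole carbon (C4), while the dipole oxygen closes onto the aminated carbon (C2). The five-membered ring is thus closed by a concerted, asynchronous, suprafacial addition of the C–N–O dipole across C2=C3, giving the trans isoxazoline 14. Elimination of dimethylamine from 14 aromatises the ring, so its two sp3 centres vanish and no stereocentre is set. The selectivity required is regiochemical (C2 must become the unsubstituted ring CH on oxygen) and the push–pull polarisation of 13 secures it. The two ortho silyloxy groups shield 9 against dimerisation to the furoxan, so the isolated dipole can be used without base. The aroyl carbonyl of 13 does not react and becomes the C9 ketone, and the volatile amine is swept out so that it does not attack the aryl silyl ethers.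

Step 10
Reactants: 15 {3-[2,4,6-tris(TBSO)-3-methoxy-5-methylphenyl]-1,2-oxazol-4-yl}[4-(TIPSO)phenyl]methanone
Product: 16 (R)-{3-[2,4,6-tris(TBSO)-3-methoxy-5-methylphenyl]-1,2-oxazol-4-yl}[4-(TIPSO)phenyl]methanol
Conditions: Me-CBS [1-methyl-3,3-diphenylhexahydropyrrolo[1,2-c][1,3,2]oxazaborole, 20 mol%, antipode chosen for the (R)-carbinol], BH3·SMe2, THF, −20 °C; MeOH quench
Reagents that add atoms: none
Why: Corey–Bakshi–Shibata reduction; the isoxazolyl group, twisted out of the carbonyl plane by its ortho-flanked 3-aryl substituent, acts as the large group and the coplanar, electron-rich 4-silyloxyphenyl as the small one, so the chosen enantiomer of the catalyst should deliver hydride to the face giving the (R)-carbinol, which is spatially the 9S centre of 22 (the descriptor changes only when C3 becomes sp3).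

Step 11
Reactants: 16 (R)-{3-[2,4,6-tris(TBSO)-3-methoxy-5-methylphenyl]-1,2-oxazol-4-yl}[4-(TIPSO)phenyl]methanol
Product: 17 4-{(R)-(TBSO)[4-(TIPSO)phenyl]methyl}-3-[2,4,6-tris(TBSO)-3-methoxy-5-methylphenyl]-1,2-oxazole
Conditions: TBSOTf, 2,6-lutidine, CH2Cl2, −78 → 0 °C
Reagents that add atoms: tert-butyldimethylsilyl triflate, CC(C)(C)[Si](C)(C)OS(=O)(=O)C(F)(F)F
Why: Silylation of a hindered secondary benzylic alcohol with a silyl triflate and a hindered pyridine base; the ether blocks retro-aldol cleavage of C3–C9 and ionisation at C9 in the open-chain stages that follow.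

Step 12
Reactants: 17 4-{(R)-(TBSO)[4-(TIPSO)phenyl]methyl}-3-[2,4,6-tris(TBSO)-3-methoxy-5-methylphenyl]-1,2-oxazole
Product: 18 (2Z)-3-amino-2-{(R)-(TBSO)[4-(TIPSO)phenyl]methyl}-3-[2,4,6-tris(TBSO)-3-methoxy-5-methylphenyl]prop-2-enal
Conditions: Mo(CO)6, MeCN/H2O (15:1), 80 °C
Reagents that add atoms: none
Why: Reductive N–O cleavage of an isoxazole by zerovalent molybdenum in wet acetonitrile (coordination at nitrogen, electron transfer, protonation by water) gives the Z β-amino enal; silyl ethers, the alkene and the benzylic C–O bond are not touched under these neutral conditions.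

Step 13
Reactants: 18 (2Z)-3-amino-2-{(R)-(TBSO)[4-(TIPSO)phenyl]methyl}-3-[2,4,6-tris(TBSO)-3-methoxy-5-methylphenyl]prop-2-enal
Product: 19 (2Z)-2-{(R)-(TBSO)[4-(TIPSO)phenyl]methyl}-3-hydroxy-1-[2,4,6-tris(TBSO)-3-methoxy-5-methylphenyl]prop-2-en-1-one
Conditions: (CO2H)2 (0.5 M aq.), THF, 23 °C
Reagents that add atoms: water, O
Why: Acid hydrolysis of a vinylogous formamide (β-enaminone to 1,3-dicarbonyl): water adds to C4 of the O-protonated enaminal and ammonia leaves; the product rests as the chelated Z enol so C3 stays trigonal, and the aryl silyl ethers keep O8a from closing onto C2 while nitrogen is still on C4.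

Step 14
Reactants: 19 (2Z)-2-{(R)-(TBSO)[4-(TIPSO)phenyl]methyl}-3-hydroxy-1-[2,4,6-tris(TBSO)-3-methoxy-5-methylphenyl]prop-2-en-1-one
Product: 22 (2S,3R)-2,5,7-trihydroxy-3-[(S)-hydroxy(4-hydroxyphenyl)methyl]-6-methoxy-8-methyl-2,3-dihydro-4H-chromen-4-one, via open-chain tetraphenol enol 20 (not isolated), via C9 silyl ether lactol 21 (not isolated)
Conditions: Bu4NF, AcOH (1:1), THF, 0 → 23 °C; pH 7 phosphate buffer
Reagents that add atoms: none
Why: Buffered fluoride desilylation: the four aryl silyl ethers go first, O8a of 20 adds to C2 (6-exo-trig hemiacetalisation) to give 21, and the secondary silyl ether is cleaved last; C2 and C3 are set under thermodynamic control (ring–chain tautomerism, enolisation) with the fixed 9S centre expected to favour the 2,3-trans lactol, and the reversible choice between O8a and O5 should favour the 5,6,7-trioxygenated chromanone, as in Wessely–Moser equilibria.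

## Compound list

1 | 2,4,6-trihydroxytoluene (2-methylbenzene-1,3,5-triol) | Cc1c(O)cc(O)cc1O | starting material
2 | N-[(2,4,6-trihydroxy-3-methylphenyl)methylidene]-N-methylmethanaminium chloride | C[N+](C)=Cc1c(O)cc(O)c(C)c1O.[Cl-] | intermediate (not isolated)
3 | 2,4,6-trihydroxy-3-methylbenzaldehyde | Cc1c(O)cc(O)c(C=O)c1O | intermediate
4 | 3-bromo-2,4,6-trihydroxy-5-methylbenzaldehyde | Cc1c(O)c(Br)c(O)c(C=O)c1O | intermediate
5 | 2,4,6-trihydroxy-3-methoxy-5-methylbenzaldehyde | COc1c(O)c(C)c(O)c(C=O)c1O | intermediate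
6 | 2,4,6-tris(TBSO)-3-methoxy-5-methylbenzaldehyde | COc1c(O[Si](C)(C)C(C)(C)C)c(C)c(O[Si](C)(C)C(C)(C)C)c(C=O)c1O[Si](C)(C)C(C)(C)C | intermediate
7 | (E)-2,4,6-tris(TBSO)-3-methoxy-5-methylbenzaldehyde oxime | COc1c(O[Si](C)(C)C(C)(C)C)c(C)c(O[Si](C)(C)C(C)(C)C)c(/C=N/O)c1O[Si](C)(C)C(C)(C)C | intermediate
8 | (Z)-N-hydroxy-2,4,6-tris(TBSO)-3-methoxy-5-methylbenzimidoyl chloride | COc1c(O[Si](C)(C)C(C)(C)C)c(C)c(O[Si](C)(C)C(C)(C)C)c(/C(Cl)=N/O)c1O[Si](C)(C)C(C)(C)C | intermediate (not isolated)
9 | 2,4,6-tris(TBSO)-3-methoxy-5-methylbenzonitrile oxide | COc1c(O[Si](C)(C)C(C)(C)C)c(C)c(O[Si](C)(C)C(C)(C)C)c(C#[N+][O-])c1O[Si](C)(C)C(C)(C)C | intermediate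
10 | 4'-hydroxyacetophenone | CC(=O)c1ccc(O)cc1 | starting material
11 | 1-[4-(TIPSO)phenyl]ethan-1-one | CC(=O)c1ccc(O[Si](C(C)C)(C(C)C)C(C)C)cc1 | intermediate
12 | N,N-dimethylformamide dimethyl acetal | COC(OC)N(C)C | starting material
13 | (E)-3-(dimethylamino)-1-[4-(TIPSO)phenyl]prop-2-en-1-one | CN(C)/C=C/C(=O)c1ccc(O[Si](C(C)C)(C(C)C)C(C)C)cc1 | intermediate
14 | racemic trans-{5-(dimethylamino)-3-[2,4,6-tris(TBSO)-3-methoxy-5-methylphenyl]-4,5-dihydro-1,2-oxazol-4-yl}[4-(TIPSO)phenyl]methanone (one enantiomer drawn) | CN(C)[C@H]1ON=C(c2c(O[Si](C)(C)C(C)(C)C)c(OC)c(O[Si](C)(C)C(C)(C)C)c(C)c2O[Si](C)(C)C(C)(C)C)[C@@H]1C(=O)c1ccc(O[Si](C(C)C)(C(C)C)C(C)C)cc1 | intermediate (not isolated)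
15 | {3-[2,4,6-tris(TBSO)-3-methoxy-5-methylphenyl]-1,2-oxazol-4-yl}[4-(TIPSO)phenyl]methanone | O=C(c1ccc(O[Si](C(C)C)(C(C)C)C(C)C)cc1)c1conc1-c1c(O[Si](C)(C)C(C)(C)C)c(OC)c(O[Si](C)(C)C(C)(C)C)c(C)c1O[Si](C)(C)C(C)(C)C | intermediate
16 | (R)-{3-[2,4,6-tris(TBSO)-3-methoxy-5-methylphenyl]-1,2-oxazol-4-yl}[4-(TIPSO)phenyl]methanol | O[C@H](c1ccc(O[Si](C(C)C)(C(C)C)C(C)C)cc1)c1conc1-c1c(O[Si](C)(C)C(C)(C)C)c(OC)c(O[Si](C)(C)C(C)(C)C)c(C)c1O[Si](C)(C)C(C)(C)C | intermediate
17 | 4-{(R)-(TBSO)[4-(TIPSO)phenyl]methyl}-3-[2,4,6-tris(TBSO)-3-methoxy-5-methylphenyl]-1,2-oxazole | CC(C)(C)[Si](C)(C)O[C@H](c1ccc(O[Si](C(C)C)(C(C)C)C(C)C)cc1)c1conc1-c1c(O[Si](C)(C)C(C)(C)C)c(OC)c(O[Si](C)(C)C(C)(C)C)c(C)c1O[Si](C)(C)C(C)(C)C | intermediate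
18 | (2Z)-3-amino-2-{(R)-(TBSO)[4-(TIPSO)phenyl]methyl}-3-[2,4,6-tris(TBSO)-3-methoxy-5-methylphenyl]prop-2-enal | CC(C)(C)[Si](C)(C)O[C@H](c1ccc(O[Si](C(C)C)(C(C)C)C(C)C)cc1)/C(C=O)=C(/N)c1c(O[Si](C)(C)C(C)(C)C)c(OC)c(O[Si](C)(C)C(C)(C)C)c(C)c1O[Si](C)(C)C(C)(C)C | intermediate
19 | (2Z)-2-{(R)-(TBSO)[4-(TIPSO)phenyl]methyl}-3-hydroxy-1-[2,4,6-tris(TBSO)-3-methoxy-5-methylphenyl]prop-2-en-1-one (enol form of the 2-formyl ketone) | O/C=C(/[C@H](O[Si](C)(C)C(C)(C)C)c1ccc(O[Si](C(C)C)(C(C)C)C(C)C)cc1)C(=O)c1c(O[Si](C)(C)C(C)(C)C)c(OC)c(O[Si](C)(C)C(C)(C)C)c(C)c1O[Si](C)(C)C(C)(C)C | intermediate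
20 | (2Z)-2-[(R)-(TBSO)(4-hydroxyphenyl)methyl]-3-hydroxy-1-(2,4,6-trihydroxy-3-methoxy-5-methylphenyl)prop-2-en-1-one | O/C=C(/[C@H](O[Si](C)(C)C(C)(C)C)c1ccc(O)cc1)C(=O)c1c(O)c(OC)c(O)c(C)c1O | intermediate (not isolated)
21 | (2S,3R)-3-[(S)-(TBSO)(4-hydroxyphenyl)methyl]-2,5,7-trihydroxy-6-methoxy-8-methyl-2,3-dihydro-4H-chromen-4-one | COc1c(O)c(C)c2c(c1O)C(=O)[C@H]([C@H](O[Si](C)(C)C(C)(C)C)c1ccc(O)cc1)[C@@H](O)O2 | intermediate (not isolated)
22 | (2S,3R)-2,5,7-trihydroxy-3-[(S)-hydroxy(4-hydroxyphenyl)methyl]-6-methoxy-8-methyl-2,3-dihydro-4H-chromen-4-one | COc1c(O)c(C)c2c(c1O)C(=O)[C@H]([C@H](O)c1ccc(O)cc1)[C@@H](O)O2 | target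

## Step count and least certain steps

Total: 14 steps. Longest linear sequence: 12 steps (steps 1–6 and 9–14); the enaminone branch adds steps 7 and 8.

**Step 9 (key step).** The cycloaddition may be slow, because the dipole carbon is flanked by two silyloxy groups and the dipolarophile is a deactivated push–pull alkene. Prolonged heating would then let the nitrile oxide isomerise to the isocyanate, and lingering dimethylamine could strip aryl silyl groups. The fallback replaces the neutral cycloaddition by an anionic addition–cyclocondensation. It sets out from 11 and 9: Claisen formylation of 11 (HCO2Et, NaH, THF) gives sodium (1Z)-3-oxo-3-[4-(TIPSO)phenyl]prop-1-en-1-olate F6. Its central carbon adds to the dipole carbon of 9 at 0 °C and the oximate oxygen closes onto the formyl carbon, giving the 5-hydroxy-4,5-dihydroisoxazole F7. Acidification with AcOH dehydrates F7, and the sequence rejoins the route at 15.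

**Step 3.** Reductive loss of bromine (bromophloroglucinols give up their halogen easily) and oxidative degradation of the polyphenoxide under hot copper/methoxide may outrun substitution. The fallback installs the methoxy oxygen by Baeyer–Villiger chemistry and sets out from 3:
- benzylation (BnBr, K2CO3, DMF) to 2,4,6-tris(benzyloxy)-3-methylbenzaldehyde F1;
- mCPBA oxidation to 2,4,6-tris(benzyloxy)-3-methylphenyl formate F2, and methanolysis (K2CO3, MeOH) to 2,4,6-tris(benzyloxy)-3-methylphenol F3;
- methylation (MeI, K2CO3, acetone) to 1,3,5-tris(benzyloxy)-2-methoxy-4-methylbenzene F4;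
- hydrogenolysis (H2, Pd/C, zerovalent palladium on carbon, EtOAc/MeOH) to 2-methoxy-4-methylbenzene-1,3,5-triol F5;
- Vilsmeier–Haack formylation under the conditions of step 1, which rejoins the route at 5.

**Step 10.** Facial discrimination between two aryl-type groups may be poor if the twisted isoxazolyl and the para-substituted phenyl are not sufficiently different for the catalyst. The fallback is a resolution and sets out from 15. NaBH4 (MeOH/THF, 0 °C) gives the racemic carbinol F8. Esterification with (S)-O-methylmandelic acid (DCC, 4-(dimethylamino)pyridine) gives the (S)-O-methylmandelate of the (R)-carbinol F9 and the (S)-O-methylmandelate of the (S)-carbinol F10, which are separated by chromatography. Reductive ester cleavage of F9 (i-Bu2AlH, CH2Cl2, −78 °C) rejoins the route at 16; F10 is cleaved likewise and reoxidised to 15.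

**Step 13.** Water may fail to add to C4: the ring A aryl group stands perpendicular to the enaminal, its ortho oxygens cover both faces of C4, and the electron-rich ring stabilises the iminium ion. Stronger acid would then be needed, under which the C9 silyl ether may ionise or silyl groups may be lost. The fallback moves the hydrolysis into the cyclic manifold and sets out from 18. Brief buffered fluoride (Bu4NF/AcOH, 0 °C) removes only the four aryl silyl groups and gives (2Z)-3-amino-2-[(R)-(TBSO)(4-hydroxyphenyl)methyl]-3-(2,4,6-trihydroxy-3-methoxy-5-methylphenyl)prop-2-enal F11. In aqueous acetate buffer O8a adds to the formyl carbon to give 4-amino-3-[(R)-(TBSO)(4-hydroxyphenyl)methyl]-6-methoxy-8-methyl-2H-chromene-2,5,7-triol F12. In F12, C4 lies in a planar fused ring with open faces, and hydrolysis of its imine tautomer rejoins the route at 21, which the fluoride of step 14 converts to 22. The price is competition from dehydration to the 4-aminobenzopyrylium ion and thence the chromone, so the buffer must stay only weakly acidic.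

**Step 14.** Slow cleavage of the secondary silyl ether would prolong the exposure of the lactol to fluoride and acetate. This invites β-elimination across C3–C9, dehydration to the chromone, closure onto O5, and an unfavourable distribution at C2 and C3. Mixtures at these labile positions can be re-equilibrated in buffered aqueous acetonitrile. The fallback changes the protecting group so that the carbinol is released within minutes, and sets out from 16. Et3SiCl/imidazole gives 4-{(R)-(TESO)[4-(TIPSO)phenyl]methyl}-3-[2,4,6-tris(TBSO)-3-methoxy-5-methylphenyl]-1,2-oxazole F13. Mo(CO)6 in wet MeCN gives (2Z)-3-amino-2-{(R)-(TESO)[4-(TIPSO)phenyl]methyl}-3-[2,4,6-tris(TBSO)-3-methoxy-5-methylphenyl]prop-2-enal F14. Cold aqueous oxalic acid gives (2Z)-2-{(R)-(TESO)[4-(TIPSO)phenyl]methyl}-3-hydroxy-1-[2,4,6-tris(TBSO)-3-methoxy-5-methylphenyl]prop-2-en-1-one F15. Buffered fluoride at 0 °C then rejoins the route at 22.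

## Further compounds

F1 | step 3 | 2,4,6-tris(benzyloxy)-3-methylbenzaldehyde | Cc1c(OCc2ccccc2)cc(OCc2ccccc2)c(C=O)c1OCc1ccccc1
F2 | step 3 | 2,4,6-tris(benzyloxy)-3-methylphenyl formate | Cc1c(OCc2ccccc2)cc(OCc2ccccc2)c(OC=O)c1OCc1ccccc1
F3 | step 3 | 2,4,6-tris(benzyloxy)-3-methylphenol | Cc1c(OCc2ccccc2)cc(OCc2ccccc2)c(O)c1OCc1ccccc1
F4 | step 3 | 1,3,5-tris(benzyloxy)-2-methoxy-4-methylbenzene | COc1c(OCc2ccccc2)cc(OCc2ccccc2)c(C)c1OCc1ccccc1
F5 | step 3 | 2-methoxy-4-methylbenzene-1,3,5-triol | COc1c(O)cc(O)c(C)c1O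
F6 | step 9 | sodium (1Z)-3-oxo-3-[4-(TIPSO)phenyl]prop-1-en-1-olate | [Na+].[O-]/C=C\C(=O)c1ccc(O[Si](C(C)C)(C(C)C)C(C)C)cc1
F7 | step 9 | {5-hydroxy-3-[2,4,6-tris(TBSO)-3-methoxy-5-methylphenyl]-4,5-dihydro-1,2-oxazol-4-yl}[4-(TIPSO)phenyl]methanone (racemic, both diastereomers) | OC1ON=C(c2c(O[Si](C)(C)C(C)(C)C)c(OC)c(O[Si](C)(C)C(C)(C)C)c(C)c2O[Si](C)(C)C(C)(C)C)C1C(=O)c1ccc(O[Si](C(C)C)(C(C)C)C(C)C)cc1
F8 | step 10 | racemic {3-[2,4,6-tris(TBSO)-3-methoxy-5-methylphenyl]-1,2-oxazol-4-yl}[4-(TIPSO)phenyl]methanol | OC(c1ccc(O[Si](C(C)C)(C(C)C)C(C)C)cc1)c1conc1-c1c(O[Si](C)(C)C(C)(C)C)c(OC)c(O[Si](C)(C)C(C)(C)C)c(C)c1O[Si](C)(C)C(C)(C)C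
F9 | step 10 | (R)-{3-[2,4,6-tris(TBSO)-3-methoxy-5-methylphenyl]-1,2-oxazol-4-yl}[4-(TIPSO)phenyl]methyl (S)-2-methoxy-2-phenylacetate | CO[C@@H](c1ccccc1)C(=O)O[C@H](c1ccc(O[Si](C(C)C)(C(C)C)C(C)C)cc1)c1conc1-c1c(O[Si](C)(C)C(C)(C)C)c(OC)c(O[Si](C)(C)C(C)(C)C)c(C)c1O[Si](C)(C)C(C)(C)C
F10 | step 10 | (S)-{3-[2,4,6-tris(TBSO)-3-methoxy-5-methylphenyl]-1,2-oxazol-4-yl}[4-(TIPSO)phenyl]methyl (S)-2-methoxy-2-phenylacetate | CO[C@@H](c1ccccc1)C(=O)O[C@@H](c1ccc(O[Si](C(C)C)(C(C)C)C(C)C)cc1)c1conc1-c1c(O[Si](C)(C)C(C)(C)C)c(OC)c(O[Si](C)(C)C(C)(C)C)c(C)c1O[Si](C)(C)C(C)(C)C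
F11 | step 13 | (2Z)-3-amino-2-[(R)-(TBSO)(4-hydroxyphenyl)methyl]-3-(2,4,6-trihydroxy-3-methoxy-5-methylphenyl)prop-2-enal | CC(C)(C)[Si](C)(C)O[C@H](c1ccc(O)cc1)/C(C=O)=C(/N)c1c(O)c(OC)c(O)c(C)c1O
F12 | step 13 | 4-amino-3-[(R)-(TBSO)(4-hydroxyphenyl)methyl]-6-methoxy-8-methyl-2H-chromene-2,5,7-triol (both C2 epimers) | COc1c(O)c(C)c2c(c1O)C(N)=C([C@H](O[Si](C)(C)C(C)(C)C)c1ccc(O)cc1)C(O)O2
F13 | step 14 | 4-{(R)-(TESO)[4-(TIPSO)phenyl]methyl}-3-[2,4,6-tris(TBSO)-3-methoxy-5-methylphenyl]-1,2-oxazole | CC[Si](CC)(CC)O[C@H](c1ccc(O[Si](C(C)C)(C(C)C)C(C)C)cc1)c1conc1-c1c(O[Si](C)(C)C(C)(C)C)c(OC)c(O[Si](C)(C)C(C)(C)C)c(C)c1O[Si](C)(C)C(C)(C)C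
F14 | step 14 | (2Z)-3-amino-2-{(R)-(TESO)[4-(TIPSO)phenyl]methyl}-3-[2,4,6-tris(TBSO)-3-methoxy-5-methylphenyl]prop-2-enal | CC[Si](CC)(CC)O[C@H](c1ccc(O[Si](C(C)C)(C(C)C)C(C)C)cc1)/C(C=O)=C(/N)c1c(O[Si](C)(C)C(C)(C)C)c(OC)c(O[Si](C)(C)C(C)(C)C)c(C)c1O[Si](C)(C)C(C)(C)C
F15 | step 14 | (2Z)-2-{(R)-(TESO)[4-(TIPSO)phenyl]methyl}-3-hydroxy-1-[2,4,6-tris(TBSO)-3-methoxy-5-methylphenyl]prop-2-en-1-one | O/C=C(/[C@H](O[Si](CC)(CC)CC)c1ccc(O[Si](C(C)C)(C(C)C)C(C)C)cc1)C(=O)c1c(O[Si](C)(C)C(C)(C)C)c(OC)c(O[Si](C)(C)C(C)(C)C)c(C)c1O[Si](C)(C)C(C)(C)C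
A1 | alternative 1 | 4-(1-ethoxyethenyl)-4-methoxy-2-methyl-3-(propan-2-yloxy)cyclobut-2-en-1-one (racemic) | CCOC(=C)C1(OC)C(OC(C)C)=C(C)C1=O
A2 | alternative 1 | 5-ethoxy-4-methoxy-2-methyl-3-(propan-2-yloxy)phenol | COc1c(OC(C)C)c(C)c(O)cc1OCC
A3 | alternative 2 | 2-{(3S)-3-(TBSO)-3-[4-(TBSO)phenyl]propanoyl}-3,5-bis(TBSO)-4-methoxy-6-methylphenyl formate | COc1c(O[Si](C)(C)C(C)(C)C)c(C)c(OC=O)c(c1O[Si](C)(C)C(C)(C)C)C(=O)C[C@H](O[Si](C)(C)C(C)(C)C)c1ccc(O[Si](C)(C)C(C)(C)C)cc1
A4 | alternative 2 | (2S,3R)-5,7-bis(TBSO)-3-{(S)-(TBSO)[4-(TBSO)phenyl]methyl}-2-hydroxy-6-methoxy-8-methyl-2,3-dihydro-4H-chromen-4-one | COc1c(O[Si](C)(C)C(C)(C)C)c(C)c2c(c1O[Si](C)(C)C(C)(C)C)C(=O)[C@H]([C@H](O[Si](C)(C)C(C)(C)C)c1ccc(O[Si](C)(C)C(C)(C)C)cc1)[C@@H](O)O2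
A5 | alternative 3 | 3-(benzyloxy)-2-(TBSO)furan | CC(C)(C)[Si](C)(C)Oc1occc1OCc1ccccc1
A6 | alternative 3 | pent-3-yn-2-one | CC#CC(C)=O
A7 | alternative 3 | 1-[6-(benzyloxy)-2-(TBSO)-4-hydroxy-3-... acetyl phenol: 1-[3-(benzyloxy)-2-(TBSO)-5-hydroxy-6-methylphenyl]ethan-1-one | CC(=O)c1c(C)c(O)cc(OCc2ccccc2)c1O[Si](C)(C)C(C)(C)C
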